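**Plan**

1. Retrosynthesis: the cyclohexene is cut at C12–C4′ and C15–C5′ (Diels–Alder) into trans-communic acid 30 and the caryophyllane acid 39 (labdane numbering for the diterpene half, primed caryophyllane numbering for the other half).
2. 30 is cut at C11–C12 (sulfolene alkylation, SO2 extrusion), then at C8–C9 and C1–C10 (both decalin rings in one radical chain) to the acyclic iodo-(Z)-enoate-yne 20. 20 is cut at the two C4 alkyl bonds (lactone enolate alkylations) and at C5–C10 (1,4-addition) back to dihydropyranone 1.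
3. Enabling feature: the quaternary C10 lies between C1 and C9, and C9 carries the one-carbon branch C11 and is bonded to C8 of the exocyclic C8=C17. C10=C9–C11 can therefore be a (Z)-β-methyl enoate (radical acceptor at C10) and C8≡C17 an alkyne that ends as the methylene.
4. Forward order: C5, then C4 on a temporary δ-lactone ring (C19–O–C7); lactone opened to the C19 ester and C7 iodide; alkyne and enoate installed; ring A (C1–C10) then ring B (C9–C8) in step 11; diene; finally the cyclohexene by [4+2]. The four- and nine-membered rings come with 31.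
5. Stereochemistry: C5 from Rh/(S)-BINAP; C4 from the lactone (CH3 anti to the C5 substituent); C10 from A(1,3) strain of the (Z)-enoate in a chair transition state; C9 from the chair-like second closure; C1′/C9′ from (−)-caryophyllene oxide; the trans-cyclononene from a stereospecific Corey–Winter elimination; C12, C4′, C5′ from the endo, outer-face Diels–Alder addition.

Key step: step 11

Assumption: commercial (−)-caryophyllene oxide is (1R,4R,5R,9S); caryophyllane numbering puts C12 on C4 and C13 on C8. For 36–39 the CIP label 4Z denotes the trans-cyclononene of β-caryophyllene (C3 and C6 trans), because the oxygenated C12 outranks C3.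

**Route**

Step 1
Reactants: 1 5,6-dihydro-2H-pyran-2-one; 2 potassium trifluoro(prop-1-en-2-yl)borate
Product: 3 (4S)-4-(prop-1-en-2-yl)oxan-2-one
Conditions: [Rh(cod)2]PF6 (3 mol %), (S)-BINAP, PhMe/H2O 4:1, 100 °C
Reagents that add atoms: none
Why: Hayashi–Miyaura rhodium-catalysed asymmetric 1,4-addition of an alkenylboron reagent to the unsaturated lactone; the (S)-BINAP–rhodium alkenyl species adds to one enantioface and sets the future C5.

Step 2
Reactants: 3 (4S)-4-(prop-1-en-2-yl)oxan-2-one; 4 1-chloro-3-iodopropane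
Product: 6 (3R,4S)-3-(3-chloropropyl)-4-(prop-1-en-2-yl)oxan-2-one, via lithium enolate 5 (not isolated)
Conditions: LiN(iPr)2, THF, −78 °C; then 4, HMPA, −78 → −30 °C
Reagents that add atoms: none
Why: Enolate alkylation (SN2) at the iodide end of 4, anti to the isopropenyl group; the new C–H centre is planarised again in step 3, so its configuration is of no consequence.

Step 3
Reactants: 6 (3R,4S)-3-(3-chloropropyl)-4-(prop-1-en-2-yl)oxan-2-one
Product: 8 (3S,4R)-3-(3-chloropropyl)-3-methyl-4-(prop-1-en-2-yl)oxan-2-one, via lithium enolate 7 (not isolated)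
Conditions: LiN(iPr)2, THF, −78 °C; MeI, −78 → −20 °C
Reagents that add atoms: iodomethane, CI
Why: Second enolate alkylation: MeI attacks the tetrasubstituted lactone enolate on the face opposite the adjacent isopropenyl group (1,2-induction in the cyclic enolate), which sets the quaternary C4 with CH3 trans and the chloropropyl chain cis to C10.

Step 4
Reactants: 8 (3S,4R)-3-(3-chloropropyl)-3-methyl-4-(prop-1-en-2-yl)oxan-2-one
Product: 10 methyl (2S,3R)-2-(3-chloropropyl)-3-(2-iodoethyl)-2,4-dimethylpent-4-enoate, via iodo acid 9 (not isolated)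
Conditions: Me3SiI, CH2Cl2, 25 °C; aq. Na2S2O3 work-up; then Me3SiCHN2, PhMe/MeOH, 0 °C
Reagents that add atoms: iodotrimethylsilane, C[Si](C)(C)I; (trimethylsilyl)diazomethane, C[Si](C)(C)C=[N+]=[N-]
Why: Silyl-assisted lactone cleavage: iodide attacks the primary O–CH2 carbon (C7) in an SN2 reaction and the liberated acid is O-methylated by the diazoalkane, neither stereocentre being involved.

Step 5
Reactants: 10 methyl (2S,3R)-2-(3-chloropropyl)-3-(2-iodoethyl)-2,4-dimethylpent-4-enoate; 11 ethynyltrimethylsilane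
Product: 13 methyl (2S,3R)-2-(3-chloropropyl)-2,4-dimethyl-3-[4-(trimethylsilyl)but-3-yn-1-yl]pent-4-enoate, via lithium silylacetylide 12 (not isolated)
Conditions: 11, n-BuLi, THF, −78 °C; then 10, HMPA, −78 → 0 °C
Reagents that add atoms: none
Why: SN2 alkylation of the lithium acetylide by the primary iodide; the primary chloride and the hindered ester react much more slowly.

Step 6
Reactants: 13 methyl (2S,3R)-2-(3-chloropropyl)-2,4-dimethyl-3-[4-(trimethylsilyl)but-3-yn-1-yl]pent-4-enoate
Product: 14 methyl (2S,3S)-3-acetyl-2-(3-chloropropyl)-2-methyl-7-(trimethylsilyl)hept-6-ynoate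
Conditions: O3, CH2Cl2/MeOH, −78 °C; then Me2S
Reagents that add atoms: ozone, [O-][O+]=O
Why: Ozonolysis with reductive work-up; the 1,1-disubstituted alkene reacts far faster than the silylalkyne, and C10 becomes the acetyl carbonyl carbon.

Step 7
Reactants: 14 methyl (2S,3S)-3-acetyl-2-(3-chloropropyl)-2-methyl-7-(trimethylsilyl)hept-6-ynoate
Product: 17 dimethyl (4R,5S)-5-(3-chloropropyl)-5-methyl-4-[4-(trimethylsilyl)but-3-yn-1-yl]hex-2-ynedioate, via enol phosphate 15 (not isolated), via alkynyllithium 16 (not isolated)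
Conditions: LiN(iPr)2, THF, −78 °C; ClP(O)(OEt)2, −78 → 0 °C; LiN(iPr)2 (2.3 equiv), −78 → 20 °C; then ClCO2Me, −78 °C
Reagents that add atoms: methyl chloroformate, COC(=O)Cl
Why: Methyl ketone to alkyne by enol phosphate elimination: kinetic enolisation at CH3 (C5–H is shielded by the quaternary C4), O-phosphorylation and elimination give the alkynyllithium, which is C-acylated by the chloroformate to the ynoate.

Step 8
Reactants: 17 dimethyl (4R,5S)-5-(3-chloropropyl)-5-methyl-4-[4-(trimethylsilyl)but-3-yn-1-yl]hex-2-ynedioate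
Product: 18 dimethyl (2Z,4R,5S)-5-(3-chloropropyl)-3,5-dimethyl-4-[4-(trimethylsilyl)but-3-yn-1-yl]hex-2-enedioate
Conditions: Me2CuLi, THF, −78 °C; MeOH quench at −78 °C
Reagents that add atoms: lithium dimethylcuprate, [Li+].C[Cu-]C
Why: syn-Carbocupration (conjugate addition of the cuprate to the ynoate) and protonation at −78 °C put CH3 and H cis, hence C5 and the ester cis, the (Z)-geometry on which step 11 relies.

Step 9
Reactants: 18 dimethyl (2Z,4R,5S)-5-(3-chloropropyl)-3,5-dimethyl-4-[4-(trimethylsilyl)but-3-yn-1-yl]hex-2-enedioate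
Product: 19 dimethyl (2Z,4R,5S)-4-(but-3-yn-1-yl)-5-(3-chloropropyl)-3,5-dimethylhex-2-enedioate
Conditions: K2CO3, MeOH, 0 → 25 °C
Reagents that add atoms: none
Why: Base-catalysed methanolysis of the alkynyl C–Si bond (protodesilylation); enoate and chloride are inert.

Step 10
Reactants: 19 dimethyl (2Z,4R,5S)-4-(but-3-yn-1-yl)-5-(3-chloropropyl)-3,5-dimethylhex-2-enedioate
Product: 20 dimethyl (2Z,4R,5S)-4-(but-3-yn-1-yl)-5-(3-iodopropyl)-3,5-dimethylhex-2-enedioate
Conditions: NaI, butan-2-one, 80 °C
Reagents that add atoms: sodium iodide, [Na+].[I-]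
Why: Finkelstein halide exchange (SN2) gives the iodide needed for radical generation.

Step 11
Reactants: 20 dimethyl (2Z,4R,5S)-4-(but-3-yn-1-yl)-5-(3-iodopropyl)-3,5-dimethylhex-2-enedioate
Product: 23 dimethyl 12,13,14,15,16-pentanorlabd-8(17)-ene-11,19-dioate (trans-decalin; H-5α, H-9α, CH3-20β, CO2Me-19β), via α-ester radical 21 (not isolated), via vinyl radical 22 (not isolated)
Conditions: (Me3Si)3SiH (1.3 equiv) and AIBN added over 8 h to 20 in PhMe (0.005 M), 90 °C
Reagents that add atoms: none
Why: Iodine abstraction gives the C1 radical, which adds 6-exo-trig to C10 (β-carbon of the enoate) and closes ring A; the resulting C9 α-ester radical closes ring B by 6-exo-dig attack on C8, and the C17 vinyl radical takes hydrogen from the silane, which carries the chain. The closest known reaction type is the tin- or silane-mediated tandem radical cyclisation of ω-halo enoates (intramolecular Giese addition followed by radical–alkyne cyclisation). C10 is controlled by A(1,3) strain: the (Z)-enoate holds H-5 in the enoate plane next to the cis ester, so the C4 tether reaches one π-face only, through a chair with C6 equatorial and CO2Me-19 axial, which places CH3-20 anti to H-5 (trans fusion). C9 is controlled by the chair-like second closure with the ester pseudo-equatorial (H-9α); this centre is α to the ester, so a minor epimer could be converged by dienolate formation and α-face protonation. The step needs 6-exo addition to outrun 7-endo addition and 1,5-hydrogen transfer, which the polarity match of the alkyl radical with the enoate β-carbon and the gem-disubstituted C4 should secure; it also needs closure of the C9 radical to outrun hydrogen transfer, which the slow donor (Me3Si)3SiH at low concentration should secure.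

Step 12
Reactants: 23 dimethyl 12,13,14,15,16-pentanorlabd-8(17)-ene-11,19-dioate
Product: 24 methyl 11-hydroxy-12,13,14,15,16-pentanorlabd-8(17)-en-19-oate
Conditions: i-Bu2AlH (2.2 equiv), CH2Cl2, −78 °C
Reagents that add atoms: none
Why: Hydride reduction (DIBAL-H) of the less hindered C11 ester; the axial 19-ester on quaternary C4, 1,3-diaxial to CH3-20, should not be attacked at −78 °C.

Step 13
Reactants: 24 methyl 11-hydroxy-12,13,14,15,16-pentanorlabd-8(17)-en-19-oate; 25 3-methyl-2,5-dihydrothiophene 1,1-dioxide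
Product: 28 methyl 11-(3-methyl-1,1-dioxo-2,5-dihydrothiophen-2-yl)-12,13,14,15,16-pentanorlabd-8(17)-en-19-oate (both epimers at the sulfolene carbon), via triflate 26 (not isolated), via lithiated sulfolene 27 (not isolated)
Conditions: Tf2O, 2,6-lutidine, CH2Cl2, −78 °C; crude triflate and 25 in THF/HMPA, then LiN(SiMe3)2, −78 °C
Reagents that add atoms: none
Why: SN2 alkylation of the C2 carbanion of 3-methyl-3-sulfolene (generated in the presence of the electrophile to outrun ring opening) by the primary triflate, a known entry to (E)-2-methyl-1,3-dienes; the sulfolene centre is lost in step 14.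

Step 14
Reactants: 28 methyl 11-(3-methyl-1,1-dioxo-2,5-dihydrothiophen-2-yl)-12,13,14,15,16-pentanorlabd-8(17)-en-19-oate
Product: 29 methyl (12E)-labda-8(17),12,14-trien-19-oate (methyl trans-communate)
Conditions: pyridine, PhMe, 110 °C, N2 stream
Reagents that add atoms: none
Why: Cheletropic extrusion of SO2, disrotatory with the C2 substituent turning outward, gives the (12E)-diene.

Step 15
Reactants: 29 methyl (12E)-labda-8(17),12,14-trien-19-oate
Product: 30 (12E)-labda-8(17),12,14-trien-19-oic acid (trans-communic acid)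
Conditions: n-PrSLi, HMPA, 25 °C; aq. HCl work-up
Reagents that add atoms: none
Why: SN2 demethylation of the hindered ester by thiolate at the methyl carbon, which avoids attack at the shielded carbonyl.

Step 16
Reactants: 31 (−)-caryophyllene oxide, (1R,4R,5R,9S)-4,5-epoxycaryophyll-8(13)-ene
Product: 32 (1R,5R,9S)-caryophylla-4(12),8(13)-dien-5-ol
Conditions: LiNEt2, Et2O, 0 → 35 °C
Reagents that add atoms: none
Why: Base-induced epoxide-to-allylic-alcohol isomerisation (syn β-elimination): the amide removes a proton from the C4 methyl group, the least substituted β-position, and C5 keeps its configuration.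

Step 17
Reactants: 32 (1R,5R,9S)-caryophylla-4(12),8(13)-dien-5-ol
Product: 33 (1R,4S,5R,9S)-4,12-epoxycaryophyll-8(13)-en-5-ol
Conditions: VO(acac)2 (5 mol %), t-BuOOH, CH2Cl2, 0 °C
Reagents that add atoms: tert-butyl hydroperoxide, CC(C)(C)OO
Why: Hydroxyl-directed vanadium-catalysed epoxidation: the peroxide bound next to the alkoxide is delivered to the C4=C12 face syn to O5 in the conformer that relieves A(1,2) strain (H-5 near C3), which should give the erythro epoxy alcohol (4S) and leave C8=C13 untouched.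

Step 18
Reactants: 33 (1R,4S,5R,9S)-4,12-epoxycaryophyll-8(13)-en-5-ol
Product: 34 [(1R,4S,5R,9S)-4,5-dihydroxycaryophyll-8(13)-en-12-yl] benzoate
Conditions: Ti(OiPr)4, PhCO2H, CH2Cl2, 25 °C
Reagents that add atoms: benzoic acid, OC(=O)c1ccccc1
Why: Ti(OiPr)4-mediated regioselective opening of the 2,3-epoxy alcohol by benzoate at the primary C12 (SN2), so C4 keeps its oxygen and configuration.

Step 19
Reactants: 34 [(1R,4S,5R,9S)-4,5-dihydroxycaryophyll-8(13)-en-12-yl] benzoate
Product: 35 4,5-cyclic thionocarbonate of 34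
Conditions: S=C(imidazol-1-yl)2, DMAP, PhMe, 100 °C
Reagents that add atoms: 1,1′-thiocarbonyldiimidazole, S=C(n1ccnc1)n1ccnc1
Why: Cyclic thionocarbonate formation (double acyl substitution) on the 4,5-diol, with both C–O bonds retained.

Step 20
Reactants: 35 4,5-cyclic thionocarbonate of 34
Product: 36 [(1R,4Z,9S)-caryophylla-4,8(13)-dien-12-yl] benzoate (trans-cyclononene)
Conditions: 1,3-dimethyl-2-phenyl-1,3,2-diazaphospholidine, THF, 40 °C
Reagents that add atoms: none
Why: Corey–Winter olefination: stereospecific syn cycloelimination of the thionocarbonate; C12 eclipses C6 and C3 eclipses H-5 in the five-membered ring, so C3 and C6 come out trans, the strained trans-cyclononene of β-caryophyllene.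

Step 21
Reactants: 36 [(1R,4Z,9S)-caryophylla-4,8(13)-dien-12-yl] benzoate
Product: 37 (1R,4Z,9S)-caryophylla-4,8(13)-dien-12-ol
Conditions: K2CO3, MeOH, 25 °C
Reagents that add atoms: none
Why: Base-catalysed transesterification (methanolysis) of the benzoate.

Step 22
Reactants: 37 (1R,4Z,9S)-caryophylla-4,8(13)-dien-12-ol
Product: 39 (1R,4Z,9S)-caryophylla-4,8(13)-dien-12-oic acid, via enal 38 (not isolated)
Conditions: MnO2, CH2Cl2, 25 °C; filter; then NaClO2, NaH2PO4, 2-methylbut-2-ene, t-BuOH/H2O, 0 °C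
Reagents that add atoms: sodium chlorite, [Na+].[O-]Cl=O
Why: Allylic oxidation with MnO2 to the enal, then Pinnick oxidation of the aldehyde; neither operation should touch the alkene geometry.

Step 23
Reactants: 30 (12E)-labda-8(17),12,14-trien-19-oic acid; 39 (1R,4Z,9S)-caryophylla-4,8(13)-dien-12-oic acid
Product: 40 CNP0330729.1 (target, [4+2] adduct of 30 and 39)
Conditions: PhMe (1 M), BHT (cat.), sealed tube, 120 °C
Reagents that add atoms: none
Why: Thermal Diels–Alder reaction of the s-cis (12E)-diene with the strained trans-cyclononene acrylic acid: the free terminus C15 bonds to the β-carbon C5′ and C12 to the carboxyl-bearing C4′; addition to the exposed outer face of the trans alkene (the face that peracids attack) with the carboxyl endo should set C12, C4′ and C5′, and the trans ring fusion follows from suprafacial addition.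

**Compound list**

1 | 5,6-dihydro-2H-pyran-2-one | O=C1C=CCCO1 | starting material
2 | potassium trifluoro(prop-1-en-2-yl)borate | [K+].CC(=C)[B-](F)(F)F | starting material
3 | (4S)-4-(prop-1-en-2-yl)oxan-2-one | CC(=C)[C@H]1CCOC(=O)C1 | intermediate
4 | 1-chloro-3-iodopropane | ClCCCI | starting material
5 | lithium enolate of 3 | CC(=C)[C@H]1CCOC(O[Li])=C1 | intermediate
6 | (3R,4S)-3-(3-chloropropyl)-4-(prop-1-en-2-yl)oxan-2-one | CC(=C)[C@H]1CCOC(=O)[C@@H]1CCCCl | intermediate
7 | lithium enolate of 6 | CC(=C)[C@H]1CCOC(O[Li])=C1CCCCl | intermediate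
8 | (3S,4R)-3-(3-chloropropyl)-3-methyl-4-(prop-1-en-2-yl)oxan-2-one | CC(=C)[C@H]1CCOC(=O)[C@@]1(C)CCCCl | intermediate
9 | (2S,3R)-2-(3-chloropropyl)-3-(2-iodoethyl)-2,4-dimethylpent-4-enoic acid | ClCCC[C@](C)(C(=O)O)[C@H](CCI)C(C)=C | intermediate
10 | methyl (2S,3R)-2-(3-chloropropyl)-3-(2-iodoethyl)-2,4-dimethylpent-4-enoate | ClCCC[C@](C)(C(=O)OC)[C@H](CCI)C(C)=C | intermediate
11 | ethynyltrimethylsilane | C#C[Si](C)(C)C | starting material
12 | lithium (trimethylsilyl)acetylide | [Li]C#C[Si](C)(C)C | intermediate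
13 | methyl (2S,3R)-2-(3-chloropropyl)-2,4-dimethyl-3-[4-(trimethylsilyl)but-3-yn-1-yl]pent-4-enoate | ClCCC[C@](C)(C(=O)OC)[C@H](CCC#C[Si](C)(C)C)C(C)=C | intermediate
14 | methyl (2S,3S)-3-acetyl-2-(3-chloropropyl)-2-methyl-7-(trimethylsilyl)hept-6-ynoate | ClCCC[C@](C)(C(=O)OC)[C@H](CCC#C[Si](C)(C)C)C(C)=O | intermediate
15 | diethyl enol phosphate of 14 (terminal enol) | ClCCC[C@](C)(C(=O)OC)[C@H](CCC#C[Si](C)(C)C)C(=C)OP(=O)(OCC)OCC | intermediate
16 | alkynyllithium from 15 | ClCCC[C@](C)(C(=O)OC)[C@H](CCC#C[Si](C)(C)C)C#C[Li] | intermediate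
17 | dimethyl (4R,5S)-5-(3-chloropropyl)-5-methyl-4-[4-(trimethylsilyl)but-3-yn-1-yl]hex-2-ynedioate | ClCCC[C@](C)(C(=O)OC)[C@H](CCC#C[Si](C)(C)C)C#CC(=O)OC | intermediate
18 | dimethyl (2Z,4R,5S)-5-(3-chloropropyl)-3,5-dimethyl-4-[4-(trimethylsilyl)but-3-yn-1-yl]hex-2-enedioate | ClCCC[C@](C)(C(=O)OC)[C@H](CCC#C[Si](C)(C)C)/C(C)=C\C(=O)OC | intermediate
19 | dimethyl (2Z,4R,5S)-4-(but-3-yn-1-yl)-5-(3-chloropropyl)-3,5-dimethylhex-2-enedioate | ClCCC[C@](C)(C(=O)OC)[C@H](CCC#C)/C(C)=C\C(=O)OC | intermediate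
20 | dimethyl (2Z,4R,5S)-4-(but-3-yn-1-yl)-5-(3-iodopropyl)-3,5-dimethylhex-2-enedioate | ICCC[C@](C)(C(=O)OC)[C@H](CCC#C)/C(C)=C\C(=O)OC | intermediate
21 | ring-A α-ester radical (radical at C9) | COC(=O)[CH][C@@]1(C)CCC[C@](C)(C(=O)OC)[C@@H]1CCC#C | intermediate
22 | bicyclic vinyl radical (radical at C17) | COC(=O)[C@H]1C(=[CH])CC[C@@H]2[C@]1(C)CCC[C@]2(C)C(=O)OC | intermediate
23 | dimethyl 12,13,14,15,16-pentanorlabd-8(17)-ene-11,19-dioate (H-5α, H-9α, CH3-20β) | COC(=O)[C@H]1C(=C)CC[C@@H]2[C@]1(C)CCC[C@]2(C)C(=O)OC | intermediate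
24 | methyl 11-hydroxy-12,13,14,15,16-pentanorlabd-8(17)-en-19-oate | OC[C@H]1C(=C)CC[C@@H]2[C@]1(C)CCC[C@]2(C)C(=O)OC | intermediate
25 | 3-methyl-2,5-dihydrothiophene 1,1-dioxide (3-methyl-3-sulfolene) | CC1=CCS(=O)(=O)C1 | starting material
26 | 11-O-triflate of 24 | FC(F)(F)S(=O)(=O)OC[C@H]1C(=C)CC[C@@H]2[C@]1(C)CCC[C@]2(C)C(=O)OC | intermediate
27 | 2-lithio-3-methyl-2,5-dihydrothiophene 1,1-dioxide | [Li]C1C(C)=CCS1(=O)=O | intermediate
28 | methyl 11-(3-methyl-1,1-dioxo-2,5-dihydrothiophen-2-yl)-12,13,14,15,16-pentanorlabd-8(17)-en-19-oate (sulfolene carbon unassigned) | CC1=CCS(=O)(=O)C1C[C@H]2C(=C)CC[C@@H]3[C@]2(C)CCC[C@]3(C)C(=O)OC | intermediate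
29 | methyl (12E)-labda-8(17),12,14-trien-19-oate | C=C/C(C)=C/C[C@H]1C(=C)CC[C@@H]2[C@]1(C)CCC[C@]2(C)C(=O)OC | intermediate
30 | (12E)-labda-8(17),12,14-trien-19-oic acid (trans-communic acid) | C=C/C(C)=C/C[C@H]1C(=C)CC[C@@H]2[C@]1(C)CCC[C@]2(C)C(=O)O | intermediate
31 | (−)-caryophyllene oxide, (1R,4R,5R,9S) | C[C@@]12CC[C@@H]3[C@H](CC3(C)C)C(=C)CC[C@H]1O2 | starting material
32 | (1R,5R,9S)-caryophylla-4(12),8(13)-dien-5-ol | C=C1CC[C@@H]2[C@H](CC2(C)C)C(=C)CC[C@H]1O | intermediate
33 | (1R,4S,5R,9S)-4,12-epoxycaryophyll-8(13)-en-5-ol | O1C[C@]12CC[C@@H]3[C@H](CC3(C)C)C(=C)CC[C@H]2O | intermediate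
34 | [(1R,4S,5R,9S)-4,5-dihydroxycaryophyll-8(13)-en-12-yl] benzoate | O=C(OC[C@@]1(O)CC[C@@H]2[C@H](CC2(C)C)C(=C)CC[C@H]1O)c1ccccc1 | intermediate
35 | 4,5-cyclic thionocarbonate of 34 | O=C(OC[C@@]12CC[C@@H]3[C@H](CC3(C)C)C(=C)CC[C@H]1OC(=S)O2)c1ccccc1 | intermediate
36 | [(1R,4Z,9S)-caryophylla-4,8(13)-dien-12-yl] benzoate (C3 and C6 trans) | O=C(OC/C1=C\CCC(=C)[C@H]2CC([C@@H]2CC1)(C)C)c1ccccc1 | intermediate
37 | (1R,4Z,9S)-caryophylla-4,8(13)-dien-12-ol | OC/C1=C\CCC(=C)[C@H]2CC([C@@H]2CC1)(C)C | intermediate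
38 | (1R,4Z,9S)-caryophylla-4,8(13)-dien-12-al | O=C/C1=C\CCC(=C)[C@H]2CC([C@@H]2CC1)(C)C | intermediate
39 | (1R,4Z,9S)-caryophylla-4,8(13)-dien-12-oic acid | OC(=O)/C1=C\CCC(=C)[C@H]2CC([C@@H]2CC1)(C)C | intermediate
40 | CNP0330729.1, [4+2] adduct of 30 (diene) and 39 (dienophile) | C=C1CC[C@H]2CC=C(C)[C@@H](C[C@H]3C(=C)CC[C@@H]4[C@]3(C)CCC[C@]4(C)C(=O)O)[C@]2(C(=O)O)CC[C@@H]2[C@@H]1CC2(C)C | target

**Summary and risks**

Total step count: 23 (diterpene acid 15 steps, sesquiterpene acid 7 steps, union 1 step). Longest linear sequence: 16 steps (steps 1–15, then step 23).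

Steps most likely to fail:

1. Step 11. The C9 α-ester radical may take hydrogen before it closes onto the alkyne, and facial selectivity at C9 in the second closure may be low. The fallback closes the two rings in separate, known operations and sets out from 20. Bu3SnH (0.1 M), AIBN, PhH, 80 °C should stop after the first closure and give the ring-A monocycle, methyl 2-(but-3-ynyl)-3-(2-methoxy-2-oxoethyl)-1,3-dimethylcyclohexane-1-carboxylate F1. LiN(iPr)2 then I2 gives the α-iodo ester F2. Iodine-atom-transfer radical cyclisation ((Bu3Sn)2, hν, PhH, no hydrogen donor present) closes ring B 6-exo-dig to the vinyl iodide F3. Bu3SnH/AIBN removes the vinylic iodine and the route is rejoined at 23.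

2. Step 23. Conversion may be low for a cycloaddition that forms a quaternary centre from a trisubstituted diene and a trisubstituted dienophile, and regio-, endo- and facial selectivity may erode at the temperature required. The fallback uses a Lewis-acid-activated aldehyde dienophile and sets out from 37 and 29. MnO2 oxidation of 37 gives enal 38, isolated this time. Me2AlCl (CH2Cl2, −78 → −20 °C) promotes its Diels–Alder reaction with ester 29 to the adduct aldehyde methyl ester F4. Pinnick oxidation gives the adduct acid methyl ester F5, and n-PrSLi/HMPA cleaves the methyl ester to rejoin the route at 40.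

3. Step 13. The sulfolene carbanion may ring-open, the neopentyl-type homoallylic triflate may ionise and rearrange, and alkylation may occur at C5 of the sulfolene instead of C2. The fallback is a cross-coupling and sets out from 24. I2, PPh3, imidazole give the primary iodide F6. Zn dust/LiCl in THF gives the alkylzinc iodide F7. Pd(PPh3)4-catalysed Negishi coupling with (E)-1-iodo-2-methylbuta-1,3-diene F8 (made from but-1-en-3-yne by Me3Al/Cp2ZrCl2 carboalumination and iodination) rejoins the route at 29.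

**Further compounds**

F1 | step 11 | methyl 2-(but-3-ynyl)-3-(2-methoxy-2-oxoethyl)-1,3-dimethylcyclohexane-1-carboxylate (C4, C5, C10 as in 23) | COC(=O)C[C@@]1(C)CCC[C@](C)(C(=O)OC)[C@@H]1CCC#C
F2 | step 11 | α-iodo ester of F1 (iodine at C9, both epimers) | COC(=O)C(I)[C@@]1(C)CCC[C@](C)(C(=O)OC)[C@@H]1CCC#C
F3 | step 11 | dimethyl 17-iodo-12,13,14,15,16-pentanorlabd-8(17)-ene-11,19-dioate (alkene geometry unassigned) | COC(=O)[C@H]1C(=CI)CC[C@@H]2[C@]1(C)CCC[C@]2(C)C(=O)OC
F4 | step 23 | 12′-aldehyde 19-methyl ester analogue of 40 | C=C1CC[C@H]2CC=C(C)[C@@H](C[C@H]3C(=C)CC[C@@H]4[C@]3(C)CCC[C@]4(C)C(=O)OC)[C@]2(C=O)CC[C@@H]2[C@@H]1CC2(C)C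
F5 | step 23 | 19-methyl ester of 40 | C=C1CC[C@H]2CC=C(C)[C@@H](C[C@H]3C(=C)CC[C@@H]4[C@]3(C)CCC[C@]4(C)C(=O)OC)[C@]2(C(=O)O)CC[C@@H]2[C@@H]1CC2(C)C
F6 | step 13 | methyl 11-iodo-12,13,14,15,16-pentanorlabd-8(17)-en-19-oate | IC[C@H]1C(=C)CC[C@@H]2[C@]1(C)CCC[C@]2(C)C(=O)OC
F7 | step 13 | alkylzinc iodide from F6 | I[Zn]C[C@H]1C(=C)CC[C@@H]2[C@]1(C)CCC[C@]2(C)C(=O)OC
F8 | step 13 | (E)-1-iodo-2-methylbuta-1,3-diene | C=C/C(C)=C/I
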